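**Retrosynthetic overview**
1. The tetrahydrofuran ring is formed last. Freeing the C6 alcohol lets it add to C3 of the ring-A enone (oxa-Michael), and the C11=C12 bond left by the key step is then hydrogenated.
2. Rings C and D are made together. Butadiene adds across C8=C9 of an α-pyruvoyl spiro-δ-lactone (Diels–Alder), and the adduct closes C13–C16 by a carbonyl-ene reaction. This sets C8, C9, C13 and C16.
3. Ring B (the lactone) comes from an intramolecular Knoevenagel condensation between the C9 aldehyde and the β-keto ester hung on O-20.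
4. The quaternary C10 is set by adding formaldehyde anti to C6. C5 is set by a desymmetrising conjugate addition of a t-BuOCH2 group to 4,4-dimethylcyclohexadienone.
5. Ring order: A (bought), then B, then C and D, then the ether bridge.

Assumption: ent-kaurane numbering (C1–C20) is used as atom labels throughout. The sense of induction of the ligand in step 2 is assigned by analogy with cyclohexenone; the mirror-image ligand is equally available.

**Step 1**
Reactants: 1 4,4-dimethylcyclohex-2-en-1-one
Product: 2 4,4-dimethylcyclohexa-2,5-dien-1-one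
Conditions: DDQ (1.3 equiv), 1,4-dioxane, reflux
Reagents that add atoms: none
Why: DDQ dehydrogenation of the enone through its dienol gives the achiral cross-conjugated dienone, and no stereocentre is involved.

**Step 2**
Reactants: 2 4,4-dimethylcyclohexa-2,5-dien-1-one; 3 tert-butyl methyl ether
Product: 6 (5R,6S)-5-(tert-butoxymethyl)-6-(dimethoxymethyl)-4,4-dimethylcyclohex-2-en-1-one, via bis(tert-butoxymethyl)zinc 4 (not isolated), via zinc dienolate 5 (not isolated)
Conditions: 3, s-BuLi/KOt-Bu, −78 °C; ZnCl2, salts filtered off; 2, Cu(OTf)2 (2 mol %), (S,R,R)-BINOL bis(1-phenylethyl)amine phosphoramidite (4 mol %), toluene, −30 °C; then HC(OMe)3, BF3·OEt2, −78 → −30 °C; aq NH4Cl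
Reagents that add atoms: trimethyl orthoformate, COC(OC)OC
Why: Proposed new method: a copper/phosphoramidite-catalysed enantioselective conjugate addition should transfer t-BuOCH2 from zinc to one enantiotopic face of either enone of 2, which sets C5, and the zinc enolate (which blocks a second addition) is then trapped at C10 by the dimethoxycarbenium ion in a Mukaiyama-type alkylation, trans to C6 but erased in step 3; the closest known reaction types are asymmetric dialkylzinc additions to 4,4-disubstituted cyclohexadienones, conjugate additions of alkoxymethylcuprates made from metalated MTBE, and Lewis-acid trapping of zinc enolates with acetals and orthoformates.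

**Step 3**
Reactants: 6 (5R,6S)-5-(tert-butoxymethyl)-6-(dimethoxymethyl)-4,4-dimethylcyclohex-2-en-1-one
Product: 7 (5S,6S)-5-(tert-butoxymethyl)-6-(dimethoxymethyl)-6-(hydroxymethyl)-4,4-dimethylcyclohex-2-en-1-one
Conditions: LDA, THF, −78 °C; monomeric CH2O, −78 °C; aq NH4Cl
Reagents that add atoms: formaldehyde, C=O
Why: C10–H is the only enolisable site, and in the aldol addition of the lithium cross-conjugated dienolate A1,2 strain holds CH2Ot-Bu axial, so formaldehyde enters on the opposite face and places C20 trans and C9 cis to C6 (10S).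

**Step 4**
Reactants: 7 (5S,6S)-5-(tert-butoxymethyl)-6-(dimethoxymethyl)-6-(hydroxymethyl)-4,4-dimethylcyclohex-2-en-1-one; 8 methyl 4,4-dimethoxy-3-oxopentanoate
Product: 9 [(1S,6S)-6-(tert-butoxymethyl)-1-(dimethoxymethyl)-5,5-dimethyl-2-oxocyclohex-3-en-1-yl]methyl 4,4-dimethoxy-3-oxopentanoate
Conditions: DMAP (20 mol %), 4 Å MS, toluene, 110 °C (−MeOH)
Reagents that add atoms: none
Why: DMAP-catalysed β-keto ester transesterification through the acylketene acylates even a neopentyl primary alcohol, blocks retro-aldol loss of C20, and touches no stereocentre.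

**Step 5**
Reactants: 9 [(1S,6S)-6-(tert-butoxymethyl)-1-(dimethoxymethyl)-5,5-dimethyl-2-oxocyclohex-3-en-1-yl]methyl 4,4-dimethoxy-3-oxopentanoate
Product: 11 (6S,11S)-11-(tert-butoxymethyl)-10,10-dimethyl-4-(2-oxopropanoyl)-2-oxaspiro[5.5]undeca-4,8-diene-3,7-dione, via keto aldehyde 10 (not isolated)
Conditions: 1 M HCl, THF, rt; then piperidinium acetate (10 mol %), 4 Å MS, CH2Cl2, rt
Reagents that add atoms: water, O
Why: Dilute acid hydrolyses the acetal and the ketal while the tert-butyl ether survives, and an intramolecular Knoevenagel condensation of the very acidic C8 methylene with the C9 aldehyde then closes the six-membered lactone (ring B) without risk to the non-enolisable C10.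

**Step 6**
Reactants: 11 (6S,11S)-11-(tert-butoxymethyl)-10,10-dimethyl-4-(2-oxopropanoyl)-2-oxaspiro[5.5]undeca-4,8-diene-3,7-dione; 12 buta-1,3-diene
Product: 14 (5S,8S,9S,10S,13S,16R)-6-tert-butoxy-16-hydroxy-1,15-dioxo-6,7-secokaura-2,11-dien-7,20-olide, via Diels–Alder adduct 13 (not isolated)
Conditions: 12 (10 equiv), BHT, toluene, sealed tube, 150 °C
Reagents that add atoms: none
Why: Proposed new method: the C8=C9 bond, activated by three carbonyl groups, should take up butadiene in a normal-demand Diels–Alder reaction (closest known type: cycloadditions of 2-acyl-2-enoates and 2-carbalkoxy-4,4-dimethylcyclohexenones with simple dienes, with any hetero-Diels–Alder adduct funnelling to the same carbocycle by a [3,3] shift) on the lactone face syn to the flat C1 carbonyl and anti to C5, whose axial CH2Ot-Bu arm covers the other face, so that suprafacial addition fixes the cis B/C fusion (8S,9S), and in 13 the axial pyruvoyl group then holds its activated C16 ketone over C13 while the only allylic C–H aligned with the π bond on that face is pseudo-axial H-11, so a type-I intramolecular carbonyl-ene reaction (closest known type: thermal ene cyclisations of α-keto esters and 1,2-diketones) closes ring D as the bicyclo[3.2.1]octene rather than the [2.2.2] isomer and, because the carbonyl oxygen must reach H-11, leaves OH endo and CH3 exo (16R).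

**Step 7**
Reactants: 14 (5S,8S,9S,10S,13S,16R)-6-tert-butoxy-16-hydroxy-1,15-dioxo-6,7-secokaura-2,11-dien-7,20-olide
Product: 16 (3S,5S,8S,9S,10S,13S,16R)-3,6-epoxy-16-hydroxy-1,15-dioxo-6,7-secokaur-11-en-7,20-olide, via primary alcohol 15 (not isolated)
Conditions: TFA–CH2Cl2 (1:1), 0 °C → rt; then aq NaHCO3
Reagents that add atoms: none
Why: Acidolysis of the tert-butyl ether frees the axial C6–OH, which adds to C3 in an intramolecular oxa-Michael reaction, and the bridge can only close on the face that carries C6, which fixes C3 as S.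

**Step 8**
Reactants: 16 (3S,5S,8S,9S,10S,13S,16R)-3,6-epoxy-16-hydroxy-1,15-dioxo-6,7-secokaur-11-en-7,20-olide
Product: 17 (3S,5S,8S,9S,10S,13R,16R)-3,6-epoxy-16-hydroxy-1,15-dioxo-6,7-secokauran-7,20-olide
Conditions: H2 (1 atm), 10% Pd/C, EtOAc, rt
Reagents that add atoms: none
Why: Heterogeneous catalytic hydrogenation saturates the only remaining C=C; no stereocentre is made (the C13 descriptor changes only through CIP ranking), and the ketones, the lactone and the tertiary alcohol are inert.

**Where each stereocentre is set:** C5 in step 2, C10 in step 3, C8, C9, C13 and C16 in step 6, and C3 in step 7. None is enolisable afterwards.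

**Compound list**
1 | 4,4-dimethylcyclohex-2-en-1-one | CC1(C)CCC(=O)C=C1 | starting material
2 | 4,4-dimethylcyclohexa-2,5-dien-1-one | CC1(C)C=CC(=O)C=C1 | intermediate
3 | tert-butyl methyl ether | COC(C)(C)C | starting material
4 | bis(tert-butoxymethyl)zinc | CC(C)(C)OC[Zn]COC(C)(C)C | intermediate
5 | (tert-butoxymethyl)zinc (3R)-3-(tert-butoxymethyl)-4,4-dimethylcyclohexa-1,5-dien-1-olate | CC1(C)C=CC(O[Zn]COC(C)(C)C)=C[C@H]1COC(C)(C)C | intermediate
6 | (5R,6S)-5-(tert-butoxymethyl)-6-(dimethoxymethyl)-4,4-dimethylcyclohex-2-en-1-one | CC1(C)C=CC(=O)[C@H](C(OC)OC)[C@H]1COC(C)(C)C | intermediate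
7 | (5S,6S)-5-(tert-butoxymethyl)-6-(dimethoxymethyl)-6-(hydroxymethyl)-4,4-dimethylcyclohex-2-en-1-one | CC1(C)C=CC(=O)[C@](C(OC)OC)(CO)[C@H]1COC(C)(C)C | intermediate
8 | methyl 4,4-dimethoxy-3-oxopentanoate | COC(=O)CC(=O)C(C)(OC)OC | starting material
9 | [(1S,6S)-6-(tert-butoxymethyl)-1-(dimethoxymethyl)-5,5-dimethyl-2-oxocyclohex-3-en-1-yl]methyl 4,4-dimethoxy-3-oxopentanoate | CC1(C)C=CC(=O)[C@](C(OC)OC)(COC(=O)CC(=O)C(C)(OC)OC)[C@H]1COC(C)(C)C | intermediate
10 | [(1S,6S)-6-(tert-butoxymethyl)-1-formyl-5,5-dimethyl-2-oxocyclohex-3-en-1-yl]methyl 3,4-dioxopentanoate | CC1(C)C=CC(=O)[C@](C=O)(COC(=O)CC(=O)C(C)=O)[C@H]1COC(C)(C)C | intermediate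
11 | (6S,11S)-11-(tert-butoxymethyl)-10,10-dimethyl-4-(2-oxopropanoyl)-2-oxaspiro[5.5]undeca-4,8-diene-3,7-dione | CC1(C)C=CC(=O)[C@]2(COC(=O)C(C(=O)C(C)=O)=C2)[C@H]1COC(C)(C)C | intermediate
12 | buta-1,3-diene | C=CC=C | starting material
13 | (5S,8S,9S,10S)-6-tert-butoxy-1,15,16-trioxo-6,7:13,16-disecokaura-2,12-dien-7,20-olide | CC1(C)C=CC(=O)[C@]3(COC(=O)[C@]4(CC=CC[C@H]43)C(=O)C(C)=O)[C@H]1COC(C)(C)C | intermediate
14 | (5S,8S,9S,10S,13S,16R)-6-tert-butoxy-16-hydroxy-1,15-dioxo-6,7-secokaura-2,11-dien-7,20-olide | CC1(C)C=CC(=O)[C@]3(COC(=O)[C@@]45C[C@@H](C=C[C@H]43)[C@@](C)(O)C5=O)[C@H]1COC(C)(C)C | intermediate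
15 | (5S,8S,9S,10S,13S,16R)-6,16-dihydroxy-1,15-dioxo-6,7-secokaura-2,11-dien-7,20-olide | CC1(C)C=CC(=O)[C@]3(COC(=O)[C@@]45C[C@@H](C=C[C@H]43)[C@@](C)(O)C5=O)[C@H]1CO | intermediate
16 | (3S,5S,8S,9S,10S,13S,16R)-3,6-epoxy-16-hydroxy-1,15-dioxo-6,7-secokaur-11-en-7,20-olide | CC1(C)[C@@H]2CC(=O)[C@]3(COC(=O)[C@@]45C[C@@H](C=C[C@H]43)[C@@](C)(O)C5=O)[C@H]1CO2 | intermediate
17 | (3S,5S,8S,9S,10S,13R,16R)-3,6-epoxy-16-hydroxy-1,15-dioxo-6,7-secokauran-7,20-olide (CNP0538153.1) | CC1(C)[C@@H]2CC(=O)[C@]3(COC(=O)[C@@]45C[C@@H](CC[C@H]43)[C@@](C)(O)C5=O)[C@H]1CO2 | target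

**Total step count:** 8. **Longest linear sequence:** 8 (1 → 17). Compounds 3, 8 and 12 are bought.

**Steps most likely to fail, with fallbacks**

Step 2. The risks are poor transfer of the alkoxymethyl group from zinc or a low ee. The fallback sets out from 2 and comes back at 6. It replaces the organometallic addition with an open-shell one. Decatungstate photocatalysis abstracts an OCH2–H from 3, and the t-BuOCH2 radical is captured by the chiral iminium ion that 2 forms with a primary-amine catalyst. This gives (R)-5-(tert-butoxymethyl)-4,4-dimethylcyclohex-2-en-1-one F1. Soft enolisation of F1 (TMSOTf, i-Pr2NEt) in the presence of HC(OMe)3 then delivers 6.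

Step 5. The risks are that the free triketone 10 is fragile or that the aldehyde is deformylated. The fallback sets out from 9 and comes back at 13. It keeps C16 masked until ring C is in place.
- Wet PPTS in acetone cleaves only the aldehyde acetal, because the α-keto ketal is deactivated. The product is [(1S,6S)-6-(tert-butoxymethyl)-1-formyl-5,5-dimethyl-2-oxocyclohex-3-en-1-yl]methyl 4,4-dimethoxy-3-oxopentanoate F2.
- Piperidinium acetate closes F2 to (6S,11S)-11-(tert-butoxymethyl)-4-(2,2-dimethoxypropanoyl)-10,10-dimethyl-2-oxaspiro[5.5]undeca-4,8-diene-3,7-dione F3.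
- A ZnCl2-promoted Diels–Alder reaction of F3 with 12 gives (5S,8S,9S,10S)-6-tert-butoxy-16,16-dimethoxy-1,15-dioxo-6,7:13,16-disecokaura-2,12-dien-7,20-olide F4.
- Aqueous HCl in THF unmasks F4 to 13, which is then heated to 14.

Step 6. The risk is that the cycloaddition stops at 13 and the ene closure does not follow. The fallback sets out from isolated 13 and comes back at 17. It replaces the pericyclic closure with a radical one.
- TFA removes the tert-butyl group to give (5S,8S,9S,10S)-6-hydroxy-1,15,16-trioxo-6,7:13,16-disecokaura-2,12-dien-7,20-olide F5.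
- F5 closes in the same flask to (3S,5S,8S,9S,10S)-3,6-epoxy-1,15,16-trioxo-6,7:13,16-disecokaur-12-en-7,20-olide F6, which no longer carries an enone.
- Hydrogen-atom-transfer conditions (Fe(acac)3, PhSiH3, EtOH, 60 °C) place H on C12, and the C13 radical adds to the activated C16 ketone with CH3 exo. This gives 17 directly.

**Further compounds**
F1 | step 2 | (R)-5-(tert-butoxymethyl)-4,4-dimethylcyclohex-2-en-1-one | CC1(C)C=CC(=O)C[C@H]1COC(C)(C)C
F2 | step 5 | [(1S,6S)-6-(tert-butoxymethyl)-1-formyl-5,5-dimethyl-2-oxocyclohex-3-en-1-yl]methyl 4,4-dimethoxy-3-oxopentanoate | CC1(C)C=CC(=O)[C@](C=O)(COC(=O)CC(=O)C(C)(OC)OC)[C@H]1COC(C)(C)C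
F3 | step 5 | (6S,11S)-11-(tert-butoxymethyl)-4-(2,2-dimethoxypropanoyl)-10,10-dimethyl-2-oxaspiro[5.5]undeca-4,8-diene-3,7-dione | CC1(C)C=CC(=O)[C@]2(COC(=O)C(C(=O)C(C)(OC)OC)=C2)[C@H]1COC(C)(C)C
F4 | step 5 | (5S,8S,9S,10S)-6-tert-butoxy-16,16-dimethoxy-1,15-dioxo-6,7:13,16-disecokaura-2,12-dien-7,20-olide | CC1(C)C=CC(=O)[C@]3(COC(=O)[C@]4(CC=CC[C@H]43)C(=O)C(C)(OC)OC)[C@H]1COC(C)(C)C
F5 | step 6 | (5S,8S,9S,10S)-6-hydroxy-1,15,16-trioxo-6,7:13,16-disecokaura-2,12-dien-7,20-olide | CC1(C)C=CC(=O)[C@]3(COC(=O)[C@]4(CC=CC[C@H]43)C(=O)C(C)=O)[C@H]1CO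
F6 | step 6 | (3S,5S,8S,9S,10S)-3,6-epoxy-1,15,16-trioxo-6,7:13,16-disecokaur-12-en-7,20-olide | CC1(C)[C@@H]2CC(=O)[C@]3(COC(=O)[C@]4(CC=CC[C@H]43)C(=O)C(C)=O)[C@H]1CO2
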